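The 14-membered carbocycle is disconnected at C9–C10, the bond between methylene C9 and the oxygen-bearing γ-carbon C10 of the butyrolactone. C10 carries the lactone oxygen, so a carboxyl group placed there gives a stabilised nucleophilic radical on decarboxylation. C9 is β to the C19 ester, so it is presented as the free terminus of a 2-substituted acrylate (C7 held as a carbinol). One photoredox decarboxylative radical conjugate addition then closes the macrocycle onto the preformed (E)-alkylidene lactone and creates C10. The open-chain acid comes from a rhodium-catalysed isopropenyl addition (C1), Z-olefination and Sharpless epoxidation (C3, C4), and a phosphonate olefination (C12=C13).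

Key step: step 17

Numbering (target atoms): C1 bears the isopropenyl group; the ring runs C1, C2 (CH2), C3 and C4 (epoxide, C4 bears methyl C18), C5 (C=O), C6 (CH2), C7 (C=O), C8 (bears ester C19), C9 (CH2), C10 (lactone CH–O), C11 (lactone CH2), C12 (bears lactone carbonyl C20), C13 (=CH), C14 (CH2). The target is (1R,3S,4S,8S,10S,12E).

Remark: C8 lies between the C19 ester and the C7 ketone and is configurationally labile; the route delivers it by equilibration and assumes that (8S) is the resting epimer of the macrocycle.

Remark: C5 and C7 are carried as carbinol epimer mixtures (as are C8 after ring closure and C10 before it); they are drawn without configuration because later steps erase or re-set them.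

Step 1
Reactants: 1 5,6-dihydro-2H-pyran-2-one; 2 isopropenylboronic acid pinacol ester
Product: 3 (4R)-4-(prop-1-en-2-yl)oxan-2-one
Conditions: [Rh(cod)Cl]2 (2.5 mol %), (R)-BINAP (6 mol %), K3PO4 (0.5 equiv), dioxane/H2O 10:1, 60 °C; 1 M HCl work-up
Reagents that add atoms: none
Why: Hayashi–Miyaura asymmetric 1,4-addition of an alkenylboron reagent to a cyclic enoate should set C1; (R)-BINAP is chosen by the established facial model, in which (S)-BINAP gives the (S) adducts of this lactone.

Step 2
Reactants: 3 (4R)-4-(prop-1-en-2-yl)oxan-2-one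
Product: 4 (4R)-4-(prop-1-en-2-yl)oxan-2-ol (lactol, anomer mixture)
Conditions: i-Bu2AlH (1.1 equiv), CH2Cl2, −78 °C; Rochelle salt work-up
Reagents that add atoms: none
Why: Partial hydride reduction of a δ-lactone at low temperature should stop at the lactol, because the tetrahedral aluminium alkoxide is stable until work-up.

Step 3
Reactants: 4 lactol; 5 ethyl 2-[bis(2,2,2-trifluoroethoxy)phosphoryl]propanoate
Product: 6 ethyl (2Z,5S)-7-hydroxy-2-methyl-5-(prop-1-en-2-yl)hept-2-enoate
Conditions: KN(SiMe3)2, 18-crown-6, THF, −78 to −20 °C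
Reagents that add atoms: none
Why: Still–Gennari olefination of the open hydroxy-aldehyde tautomer should give the kinetic (Z)-enoate (C2 cis to C5) that later becomes the cis-epoxide; C1 is untouched.

Step 4
Reactants: 6 hydroxy (Z)-enoate
Product: 7 ethyl (2Z,5S)-7-[(tert-butyldimethylsilyl)oxy]-2-methyl-5-(prop-1-en-2-yl)hept-2-enoate
Conditions: TBSCl, imidazole, DMF, 0 °C to rt
Reagents that add atoms: tert-butyldimethylsilyl chloride CC(C)(C)[Si](C)(C)Cl
Why: Standard silylation of the primary C13 alcohol should mask it through the reductions and oxidations that follow.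

Step 5
Reactants: 7 silyl ether (Z)-enoate
Product: 8 (2Z,5S)-7-[(tert-butyldimethylsilyl)oxy]-2-methyl-5-(prop-1-en-2-yl)hept-2-en-1-ol
Conditions: i-Bu2AlH (2.5 equiv), CH2Cl2, −78 °C
Reagents that add atoms: none
Why: 1,2-Reduction of the enoate by the aluminium hydride should give the (Z)-allylic alcohol without touching the alkene geometry.

Step 6
Reactants: 8 (Z)-allylic alcohol
Product: 9 [(2R,3S)-3-{(2R)-4-[(tert-butyldimethylsilyl)oxy]-2-(prop-1-en-2-yl)butyl}-2-methyloxiran-2-yl]methanol
Conditions: Ti(OiPr)4, D-(−)-diethyl tartrate, t-BuOOH, 4 Å MS, CH2Cl2, −20 °C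
Reagents that add atoms: tert-butyl hydroperoxide CC(C)(C)OO
Why: Sharpless asymmetric epoxidation should set C3 and C4 under reagent control (D-tartrate delivers oxygen to the face that gives the 2R,3S epoxy alcohol), the Z-olefin fixing the cis relation of C2 and C5; the isopropenyl group has no directing hydroxyl and should stay intact.

Step 7
Reactants: 9 epoxy alcohol
Product: 10 (2S,3S)-3-{(2R)-4-[(tert-butyldimethylsilyl)oxy]-2-(prop-1-en-2-yl)butyl}-2-methyloxirane-2-carbaldehyde
Conditions: Dess–Martin periodinane, pyridine, CH2Cl2, 0 °C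
Reagents that add atoms: none
Why: Buffered Dess–Martin oxidation should give the epoxy aldehyde, which has a quaternary α-carbon and therefore cannot epimerise.

Step 8
Reactants: 10 epoxy aldehyde; 11 methyl acetate
Product: 12 methyl 3-hydroxy-3-(oxiranyl)propanoate (C5 carbinol, C6–C7 ester; C1, C3, C4 as in 10; C5 epimer mixture)
Conditions: LiN(i-Pr)2, THF, −78 °C; AcOH quench at −78 °C
Reagents that add atoms: none
Why: Acetate aldol addition of the lithium ester enolate should form C5–C6; the new C5 carbinol is not controlled and is erased in step 19, and the cold quench avoids Payne rearrangement.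

Step 9
Reactants: 12 β-hydroxy ester
Product: 13 C5 silyl ether of 12
Conditions: TBSOTf, 2,6-lutidine, CH2Cl2, −78 °C
Reagents that add atoms: tert-butyldimethylsilyl triflate CC(C)(C)[Si](C)(C)OS(=O)(=O)C(F)(F)F
Why: Silyl triflate with a hindered base should protect the hindered C5 carbinol and so block retro-aldol and Payne pathways.

Step 10
Reactants: 13 β-silyloxy ester
Product: 14 C7 aldehyde (3-silyloxy-3-(oxiranyl)propanal)
Conditions: i-Bu2AlH (1.1 equiv), CH2Cl2, −78 °C; Rochelle salt work-up
Reagents that add atoms: none
Why: Low-temperature partial reduction of a β-silyloxy methyl ester should stop at the aldehyde; the trisubstituted epoxide is inert to the hydride at −78 °C.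

Step 11
Reactants: 14 C7 aldehyde; 15 methyl propiolate
Product: 17 methyl 2-[1-hydroxyalkyl]acrylate (C7 carbinol with C8=C9 and ester C19; C7 epimer mixture), via vinylalane 16 (not isolated)
Conditions: i-Bu2AlH, N-methylmorpholine N-oxide, THF, 0 °C; then 15; then 14, 0 °C to rt
Reagents that add atoms: none
Why: Hydroalumination of the propiolate gives the α-(methoxycarbonyl)vinylalane, whose 1,2-addition to the aldehyde (vinylalumination, a Baylis–Hillman-type result) should form C7–C8; C7 is not controlled and is erased in step 19.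

Step 12
Reactants: 17 bis-silyl ether acrylate
Product: 18 C13,C7-diol (C5 silyl ether retained)
Conditions: HF·pyridine, pyridine, THF, 0 °C
Reagents that add atoms: none
Why: Buffered HF·pyridine should cleave the primary C13 silyl ether much faster than the hindered secondary C5 silyl ether.

Step 13
Reactants: 18 diol
Product: 19 C13 aldehyde (C7 carbinol free)
Conditions: TEMPO (cat.), PhI(OAc)2, CH2Cl2, rt
Reagents that add atoms: none
Why: Oxoammonium-mediated oxidation should take the unhindered primary C13 alcohol selectively over the hindered, electron-poor secondary C7 carbinol.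

Step 14
Reactants: 20 ethyl oxirane-2-carboxylate (racemic); 21 triethyl phosphonoacetate
Product: 23 ethyl 4-(diethoxyphosphoryl)-5-oxooxolane-2-carboxylate (diastereomer mixture), via open-chain hydroxy diester 22 (not isolated)
Conditions: NaOEt, EtOH, 0 °C to reflux; AcOH quench
Reagents that add atoms: none
Why: The phosphonoacetate anion should open the glycidate at its unsubstituted carbon and the resulting alkoxide should lactonise onto the phosphonoacetate ester (epoxide opening then lactonisation), giving the ring with C10, C11, C12 and C20.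

Step 15
Reactants: 23 phosphonate lactone ethyl ester
Product: 25 4-(diethoxyphosphoryl)-5-oxooxolane-2-carboxylic acid, via hydroxy diacid 24 (not isolated)
Conditions: LiOH, THF/H2O, 0 °C to rt; then 2 M HCl; then TsOH (cat.), toluene, 60 °C
Reagents that add atoms: water O
Why: Saponification should cleave the ethyl ester and open the lactone while the phosphonate diester survives; acid then re-closes the only possible γ-lactone.

Step 16
Reactants: 19 C13 aldehyde; 25 phosphonate lactone acid
Product: 26 seco acid: (E)-alkylidene lactone with a carboxyl group on C10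
Conditions: LiCl, DBU (3 equiv), MeCN, 0 °C to rt; pH 3 work-up
Reagents that add atoms: none
Why: Horner–Wadsworth–Emmons olefination under Masamune–Roush conditions (the carboxylate is a spectator) should form C12=C13, with the thermodynamically preferred E isomer (C14 trans to the lactone carbonyl) expected to dominate.

Step 17
Reactants: 26 seco acid
Product: 29 macrocyclic lactone with C5 silyl ether and C7 carbinol (10S; C5/C7/C8 epimer mixture), via C10 lactonyl radical 27 (not isolated), via macrocyclic C8 radical 28 (not isolated)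
Conditions: [Ir(dF(CF3)ppy)2(dtbbpy)]PF6 (5 mol %), K2HPO4 (1.2 equiv), degassed DMF (1 mM), blue LEDs, rt
Reagents that add atoms: none
Why: The carboxylate of 26 is oxidised by the photoexcited trivalent iridium complex and loses CO2 to give the oxygen-stabilised C10 radical 27, which attacks the unsubstituted acrylate terminus C9; the ester-stabilised C8 radical 28 is then reduced by the divalent iridium complex to the enolate and protonated. The closest known reactions are photoredox decarboxylative conjugate-addition macrocyclisations of peptides and tin-hydride endo radical macrocyclisations onto acrylates. The 14-membered carbocycle closes in a 14-endo-trig mode, and the lactone is already in place and unchanged. C10 is set by which face of the planar radical the returning chain attacks, a choice governed only by the conformation of the macrocyclic transition state as biased by C1 and the cis-epoxide, so the required (10S) epimer may have to be separated from its epimer; C8 is set by protonation and is re-equilibrated in step 19. The step needs ring closure to beat oligomerisation (high dilution) and the nucleophilic radical to choose the electron-poor acrylate over the isopropenyl group and C13 (attack there would close a four-membered ring). A 1,5-hydrogen shift from C14 is excluded because the (E)-alkylidene holds C14 in the lactone plane well beyond reach of C10.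

Step 18
Reactants: 29 macrocyclic silyl ether
Product: 30 macrocyclic C5,C7-diol
Conditions: Bu4NF, AcOH (1:1), THF, rt to 40 °C
Reagents that add atoms: none
Why: Acetic acid-buffered fluoride should remove the hindered C5 silyl ether without Payne rearrangement, retro-aldol cleavage or elimination at the β-hydroxy ester.

Step 19
Reactants: 30 macrocyclic diol
Product: 31 CNP0108136.1 (target)
Conditions: Dess–Martin periodinane (3 equiv), pyridine, CH2Cl2, 0 °C to rt; pH 7 buffer work-up
Reagents that add atoms: none
Why: Double Dess–Martin oxidation of the 1,3-diol should give the C5/C7 β-diketone (epoxy ketone and β-keto ester at once); C8 then equilibrates through its enol to the resting (8S) epimer.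

Compound list
1 | 5,6-dihydro-2H-pyran-2-one | O=C1C=CCCO1 | starting material
2 | isopropenylboronic acid pinacol ester | CC(=C)B1OC(C)(C)C(C)(C)O1 | starting material
3 | (4R)-4-(prop-1-en-2-yl)oxan-2-one | C=C(C)[C@@H]1CCOC(=O)C1 | intermediate
4 | (4R)-4-(prop-1-en-2-yl)oxan-2-ol (anomer mixture) | C=C(C)[C@@H]1CCOC(O)C1 | intermediate
5 | ethyl 2-[bis(2,2,2-trifluoroethoxy)phosphoryl]propanoate | CCOC(=O)C(C)P(=O)(OCC(F)(F)F)OCC(F)(F)F | starting material
6 | ethyl (2Z,5S)-7-hydroxy-2-methyl-5-(prop-1-en-2-yl)hept-2-enoate | C=C(C)[C@@H](C/C=C(/C)C(=O)OCC)CCO | intermediate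
7 | ethyl (2Z,5S)-7-[(tert-butyldimethylsilyl)oxy]-2-methyl-5-(prop-1-en-2-yl)hept-2-enoate | C=C(C)[C@@H](C/C=C(/C)C(=O)OCC)CCO[Si](C)(C)C(C)(C)C | intermediate
8 | (2Z,5S)-7-[(tert-butyldimethylsilyl)oxy]-2-methyl-5-(prop-1-en-2-yl)hept-2-en-1-ol | C=C(C)[C@@H](C/C=C(/C)CO)CCO[Si](C)(C)C(C)(C)C | intermediate
9 | [(2R,3S)-3-{(2R)-4-[(tert-butyldimethylsilyl)oxy]-2-(prop-1-en-2-yl)butyl}-2-methyloxiran-2-yl]methanol | C=C(C)[C@@H](C[C@@H]1O[C@]1(C)CO)CCO[Si](C)(C)C(C)(C)C | intermediate
10 | (2S,3S)-3-{(2R)-4-[(tert-butyldimethylsilyl)oxy]-2-(prop-1-en-2-yl)butyl}-2-methyloxirane-2-carbaldehyde | C=C(C)[C@@H](C[C@@H]1O[C@]1(C)C=O)CCO[Si](C)(C)C(C)(C)C | intermediate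
11 | methyl acetate | COC(C)=O | starting material
12 | β-hydroxy ester: methyl 3-hydroxy-3-(oxiranyl)propanoate, oxirane and side chain as in 10, C5 epimers | C=C(C)[C@@H](C[C@@H]1O[C@]1(C)C(O)CC(=O)OC)CCO[Si](C)(C)C(C)(C)C | intermediate
13 | C5 tert-butyldimethylsilyl ether of 12 | C=C(C)[C@@H](C[C@@H]1O[C@]1(C)C(O[Si](C)(C)C(C)(C)C)CC(=O)OC)CCO[Si](C)(C)C(C)(C)C | intermediate
14 | C7 aldehyde: 3-silyloxy-3-(oxiranyl)propanal | C=C(C)[C@@H](C[C@@H]1O[C@]1(C)C(O[Si](C)(C)C(C)(C)C)CC=O)CCO[Si](C)(C)C(C)(C)C | intermediate
15 | methyl propiolate | C#CC(=O)OC | starting material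
16 | methyl 2-(diisobutylalumanyl)acrylate (vinylalane, not isolated) | C=C(C(=O)OC)[Al](CC(C)C)CC(C)C | intermediate
17 | C7 carbinol acrylate with C5 and C13 silyl ethers (C5, C7 epimers) | C=C(C)[C@@H](C[C@@H]1O[C@]1(C)C(O[Si](C)(C)C(C)(C)C)CC(O)C(=C)C(=O)OC)CCO[Si](C)(C)C(C)(C)C | intermediate
18 | C13,C7-diol with C5 silyl ether | C=C(C)[C@@H](C[C@@H]1O[C@]1(C)C(O[Si](C)(C)C(C)(C)C)CC(O)C(=C)C(=O)OC)CCO | intermediate
19 | C13 aldehyde with free C7 carbinol and C5 silyl ether | C=C(C)[C@@H](C[C@@H]1O[C@]1(C)C(O[Si](C)(C)C(C)(C)C)CC(O)C(=C)C(=O)OC)CC=O | intermediate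
20 | ethyl oxirane-2-carboxylate (racemic ethyl glycidate) | CCOC(=O)C1CO1 | starting material
21 | triethyl phosphonoacetate | CCOC(=O)CP(=O)(OCC)OCC | starting material
22 | diethyl 2-(diethoxyphosphoryl)-4-hydroxypentanedioate (not isolated) | CCOC(=O)C(O)CC(C(=O)OCC)P(=O)(OCC)OCC | intermediate
23 | ethyl 4-(diethoxyphosphoryl)-5-oxooxolane-2-carboxylate | CCOC(=O)C1CC(P(=O)(OCC)OCC)C(=O)O1 | intermediate
24 | 2-(diethoxyphosphoryl)-4-hydroxypentanedioic acid (not isolated) | OC(=O)C(O)CC(C(=O)O)P(=O)(OCC)OCC | intermediate
25 | 4-(diethoxyphosphoryl)-5-oxooxolane-2-carboxylic acid | OC(=O)C1CC(P(=O)(OCC)OCC)C(=O)O1 | intermediate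
26 | seco acid: (E)-4-alkylidene-5-oxooxolane-2-carboxylic acid carrying the C1–C9 chain | C=C(C)[C@@H](C[C@@H]1O[C@]1(C)C(O[Si](C)(C)C(C)(C)C)CC(O)C(=C)C(=O)OC)C/C=C2\CC(C(=O)O)OC2=O | intermediate
27 | C10 lactonyl radical (not isolated) | C=C(C)[C@@H](C[C@@H]1O[C@]1(C)C(O[Si](C)(C)C(C)(C)C)CC(O)C(=C)C(=O)OC)C/C=C2\C[CH]OC2=O | intermediate
28 | macrocyclic C8 radical (not isolated) | C=C(C)[C@@H]1C/C=C2\C[C@H](C[C](C(=O)OC)C(O)CC(O[Si](C)(C)C(C)(C)C)[C@@]3(C)O[C@H]3C1)OC2=O | intermediate
29 | macrocyclic lactone, C5 silyl ether, C7 carbinol, (1R,3S,4S,10S,12E) | C=C(C)[C@@H]1C/C=C2\C[C@H](CC(C(=O)OC)C(O)CC(O[Si](C)(C)C(C)(C)C)[C@@]3(C)O[C@H]3C1)OC2=O | intermediate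
30 | macrocyclic C5,C7-diol | C=C(C)[C@@H]1C/C=C2\C[C@H](CC(C(=O)OC)C(O)CC(O)[C@@]3(C)O[C@H]3C1)OC2=O | intermediate
31 | CNP0108136.1, (1R,3S,4S,8S,10S,12E) | C=C(C)[C@@H]1C/C=C2\C[C@H](C[C@H](C(=O)OC)C(=O)CC(=O)[C@@]3(C)O[C@H]3C1)OC2=O | target

Total step count: 19. Longest linear sequence: 17 steps (steps 1–13 and 16–19); steps 14 and 15 make the phosphonate partner.

Steps most likely to fail

Step 17 (key step). The acyloxy-substituted carboxylate may be oxidised too slowly by the photocatalyst, so that back electron transfer and oligomerisation at the required dilution win over ring closure; the two faces of the planar C10 radical may also be poorly differentiated. Fallback: from 26, coupling with N-hydroxyphthalimide (N,N'-diisopropylcarbodiimide, DMAP, CH2Cl2) should give the redox-active N-(acyloxy)phthalimide ester F1. Reductive fragmentation of F1 (Ru(bpy)3Cl2, Hantzsch ester, i-Pr2NEt, CH2Cl2, 1 mM, blue LEDs) generates the same C10 radical without any carboxylate oxidation or base, and the C8 radical is quenched by hydrogen-atom transfer. This returns to 29; the C10 epimers are separated there if the face selectivity stays low.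

Step 16. The olefination may give incomplete E selectivity, and the phosphonate anion or DBU may add to the acrylate or disturb the free β-hydroxy acrylate. Fallback: from 19, Wittig methylenation (Ph3P=CH2, THF, −78 to 0 °C) should give the terminal alkene F2. Cross-metathesis of F2 with 4-methylidene-5-oxooxolane-2-carboxylic acid F3 (made from glyoxylic acid and 2-(bromomethyl)acrylic acid by indium-mediated allylation in water and lactonisation) then forms C12=C13. The catalyst is the second-generation Hoveyda–Grubbs catalyst RuCl2(H2IMes)(=CH-2-(i-PrO)C6H4) with 2,6-dichloro-1,4-benzoquinone in CH2Cl2 at 40 °C, and the sequence returns to 26.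

Step 3. The lactol may open too slowly at low temperature, so that warming erodes the Z selectivity and lets the liberated C13 alkoxide close onto the new enoate by oxa-Michael addition. Fallback: from 3, aminolysis with Me(MeO)NH·HCl and AlMe3 should give the hydroxy Weinreb amide F4. Silylation (TBSCl, imidazole) gives the silyl ether F5, and i-Bu2AlH at −78 °C gives the discrete aldehyde F6. The same Still–Gennari olefination with 5 then returns directly to 7.

Further compounds
F1 | step 17 | N-(acyloxy)phthalimide ester of seco acid 26 | C=C(C)[C@@H](C[C@@H]1O[C@]1(C)C(O[Si](C)(C)C(C)(C)C)CC(O)C(=C)C(=O)OC)C/C=C2\CC(C(=O)ON3C(=O)c4ccccc4C3=O)OC2=O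
F2 | step 16 | terminal alkene from methylenation of aldehyde 19 | C=C(C)[C@@H](C[C@@H]1O[C@]1(C)C(O[Si](C)(C)C(C)(C)C)CC(O)C(=C)C(=O)OC)CC=C
F3 | step 16 | 4-methylidene-5-oxooxolane-2-carboxylic acid | C=C1CC(C(=O)O)OC1=O
F4 | step 3 | (3R)-5-hydroxy-N-methoxy-N-methyl-3-(prop-1-en-2-yl)pentanamide | C=C(C)[C@@H](CC(=O)N(C)OC)CCO
F5 | step 3 | (3R)-5-[(tert-butyldimethylsilyl)oxy]-N-methoxy-N-methyl-3-(prop-1-en-2-yl)pentanamide | C=C(C)[C@@H](CC(=O)N(C)OC)CCO[Si](C)(C)C(C)(C)C
F6 | step 3 | (3R)-5-[(tert-butyldimethylsilyl)oxy]-3-(prop-1-en-2-yl)pentanal | C=C(C)[C@@H](CC=O)CCO[Si](C)(C)C(C)(C)C
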